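**Plan**

- Ring A is numbered C1 (OMe), C2 (H), C3 (OH), C4 (4-hydroxybenzyl), C5 (CH2CH2 link to ring B), C6 (4-hydroxybenzyl). Its OH and OMe are meta, and C4, next to the OH, carries a benzylic carbon; with that carbon as a ketone, ring A is a 2-hydroxy-4-methoxyaryl ketone, the pattern a 1,3-dimethoxy-1-silyloxydiene gives with an alkynyl ketone.
- Retrosynthesis: the four phenols are masked as benzyl ethers and the C4 benzylic CH2 is taken back to C=O. Ring A is then cut at C3–C4 and C5–C6 into a 4-benzylated Brassard-type diene (C1, C2, C3, C6) and an aryl alkynyl ketone (C4, C5, ring B).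
- The diene is cut at O–Si, at the enol ether C–O and at the γ-C–CH2Ar bond (methyl acetoacetate plus 4-(benzyloxy)benzyl chloride). The ynone is cut at the acyl–alkyne bond, at the ArCH–CH2C≡CH bond (aldehyde plus propargyl bromide) and at the ring B aryl–CH2 bond (Negishi).
- Forward: steps 1–3 make the diene and steps 4–7 the ynone (ring B diarylmethane first, then the chain). Step 8 closes ring A, the only ring formed; steps 9–11 reduce the ketone to CH2 and free the four phenols.
- The target is achiral; the stereocentres of three intermediates are racemic and are removed again, so none has to be controlled.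

Key step: step 8

**Remarks on the chemistry**

- The diene is taken as the (1Z,3Z) isomer expected from carbonyl-directed γ-deprotonation of the E-enoate. Its geometry is erased on aromatisation, so an isomer mixture at the ketene acetal end would serve as well.
- 2-(Benzyloxy)-5-bromobenzaldehyde and 4-(benzyloxy)benzoyl chloride are taken as purchasable.
- Ring B is the 2-hydroxy-5-(4-hydroxybenzyl)phenyl ring.

**Route**

Step 1
Reactants: 1 methyl acetoacetate; 2 4-(benzyloxy)benzyl chloride
Product: 4 methyl 5-[4-(benzyloxy)phenyl]-3-oxopentanoate, via methyl acetoacetate dianion 3 (not isolated)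
Conditions: NaH, THF, 0 °C; n-BuLi, 0 °C; then 2, 0 °C to rt; 1 M HCl quench
Reagents that add atoms: none
Why: Weiler dianion alkylation, in which the sodium lithium dianion reacts with the benzylic chloride only at its more basic terminal (γ) carbon, the carbon that becomes C6 of ring A.

Step 2
Reactants: 4 methyl 5-[4-(benzyloxy)phenyl]-3-oxopentanoate
Product: 6 methyl (E)-5-[4-(benzyloxy)phenyl]-3-methoxypent-2-enoate, via dimethyl ketal 5 (not isolated)
Conditions: HC(OMe)3 (neat), conc. H2SO4 (cat.), rt; then 50 °C under reduced pressure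
Reagents that add atoms: trimethyl orthoformate, COC(OC)OC
Why: Acid-catalysed ketalisation by the orthoformate and loss of methanol (enol ether formation) should give the conjugated β-methoxy enoate, the E isomer being thermodynamically favoured as for methyl 3-methoxybut-2-enoate.

Step 3
Reactants: 6 methyl (E)-5-[4-(benzyloxy)phenyl]-3-methoxypent-2-enoate
Product: 8 (1Z,3Z)-5-[4-(benzyloxy)phenyl]-1,3-dimethoxy-1-(trimethylsilyloxy)penta-1,3-diene, via lithium dienolate 7 (not isolated)
Conditions: LiN(iPr)2 (LDA), THF, −78 °C; Me3SiCl, −78 °C to rt; non-aqueous work-up (pentane, filtration under argon); used at once in step 8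
Reagents that add atoms: chlorotrimethylsilane, C[Si](C)(C)Cl
Why: Kinetic γ-deprotonation of a β-methoxy enoate guided by the ester carbonyl, then O-silylation of the dienolate, is the standard silyl dienol ether preparation of Brassard-type dienes and their 4-alkyl homologues.

Step 4
Reactants: 2 4-(benzyloxy)benzyl chloride; 9 2-(benzyloxy)-5-bromobenzaldehyde
Product: 11 2-(benzyloxy)-5-[4-(benzyloxy)benzyl]benzaldehyde, via benzylic zinc chloride 10 (not isolated)
Conditions: 2, Zn dust, LiCl, THF, 25 °C; then slow addition to 9, Pd(OAc)2 (1 mol%), SPhos (2 mol%), THF, 25 °C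
Reagents that add atoms: none
Why: Negishi coupling, in which the LiCl-solubilised benzylic zinc chloride should cross-couple with the aryl bromide under Pd(OAc)2/SPhos faster than it adds to the electron-rich ortho-alkoxy aldehyde, provided it is added slowly.

Step 5
Reactants: 11 2-(benzyloxy)-5-[4-(benzyloxy)benzyl]benzaldehyde; 12 propargyl bromide
Product: 14 rac-1-{2-(benzyloxy)-5-[4-(benzyloxy)benzyl]phenyl}but-3-yn-1-ol, via allenylzinc bromide 13 (not isolated)
Conditions: Zn dust, THF, 0 °C to rt; then 1 M HCl, 0 °C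
Reagents that add atoms: none
Why: Zinc-mediated Barbier propargylation, in which the allenylzinc species adds through a six-membered SE2' transition state to give the homopropargylic alcohol as a racemate whose stereocentre is removed in step 6.

Step 6
Reactants: 14 rac-1-{2-(benzyloxy)-5-[4-(benzyloxy)benzyl]phenyl}but-3-yn-1-ol
Product: 15 1-(benzyloxy)-4-[4-(benzyloxy)benzyl]-2-(but-3-yn-1-yl)benzene
Conditions: Et3SiH (3 equiv), CF3CO2H (5 equiv), CH2Cl2, 0 °C
Reagents that add atoms: none
Why: Ionic hydrogenation of a secondary benzylic alcohol, in which the ortho-benzyloxy group stabilises the cation that the silane reduces, while the terminal alkyne and the aryl benzyl ethers should survive cold dilute acid.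

Step 7
Reactants: 15 1-(benzyloxy)-4-[4-(benzyloxy)benzyl]-2-(but-3-yn-1-yl)benzene; 16 4-(benzyloxy)benzoyl chloride
Product: 17 5-{2-(benzyloxy)-5-[4-(benzyloxy)benzyl]phenyl}-1-[4-(benzyloxy)phenyl]pent-2-yn-1-one
Conditions: PdCl2(PPh3)2 (2 mol%), CuI (4 mol%), Et3N, THF, rt
Reagents that add atoms: none
Why: Acyl Sonogashira coupling, in which oxidative addition of the aroyl chloride to zerovalent palladium, transfer of the copper acetylide and reductive elimination should give the ynone directly under conditions harmless to benzyl ethers.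

Step 8
Reactants: 8 (1Z,3Z)-5-[4-(benzyloxy)phenyl]-1,3-dimethoxy-1-(trimethylsilyloxy)penta-1,3-diene; 17 5-{2-(benzyloxy)-5-[4-(benzyloxy)benzyl]phenyl}-1-[4-(benzyloxy)phenyl]pent-2-yn-1-one
Product: 20 [2-{2-[2-(benzyloxy)-5-(4-benzyloxybenzyl)phenyl]ethyl}-3-(4-benzyloxybenzyl)-6-hydroxy-4-methoxyphenyl][4-(benzyloxy)phenyl]methanone, via cyclohexadiene cycloadduct 18 (not isolated), via aryl trimethylsilyl ether 19 (not isolated)
Conditions: 8 (3 equiv), toluene, 110 °C, sealed tube; then 1 M HCl, THF, rt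
Reagents that add atoms: none
Why: The electron-rich diene 8 and the electron-poor ynone 17 should combine in a normal-demand, strongly asynchronous [4+2] cycloaddition in which the nucleophilic C4 terminus of the diene bonds to the β-carbon of the ynone (C5–C6 of ring A) and the ketene acetal carbon bonds to the α-carbon (C3–C4), giving cyclohexa-1,4-diene 18. The closest known reaction type is the Diels–Alder/aromatisation of Brassard- and Chan-type 1-alkoxy-1-silyloxydienes with acetylenic ketones and esters, which gives 2-hydroxy-4-methoxyaryl carbonyl compounds. Ring A, the only ring closed, arises by this intermolecular six-membered cycloaddition (if the process is stepwise, by Mukaiyama–Michael addition followed by 6-exo-trig closure of the allenolate on the silyl oxocarbenium carbon). The two sp3 centres of 18 (cis, from suprafacial addition to the diene) disappear when methanol is lost across C3 and C6 to give silyl ether 19, so no stereocentre has to be controlled. The step needs regioselectivity, secured because the largest HOMO coefficient of the diene (C4) and the largest LUMO coefficient of the ynone (β-carbon) coincide, and it needs loss of methanol rather than silanol, favoured because the silyl ketal collapses on acidic hydrolysis to the carbonyl-chelated phenol. The benzyl group lies on the outside of the s-cis diene and the alkyne is sterically slim, so the crowded ring should still form on heating.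

Step 9
Reactants: 20 [2-{2-[2-(benzyloxy)-5-(4-benzyloxybenzyl)phenyl]ethyl}-3-(4-benzyloxybenzyl)-6-hydroxy-4-methoxyphenyl][4-(benzyloxy)phenyl]methanone
Product: 21 rac-3-{2-[2-(benzyloxy)-5-(4-benzyloxybenzyl)phenyl]ethyl}-4-(4-benzyloxybenzyl)-2-{[4-(benzyloxy)phenyl](hydroxy)methyl}-5-methoxyphenol
Conditions: NaBH4, THF/MeOH, 0 °C to rt
Reagents that add atoms: none
Why: Borohydride reduction of the diaryl ketone to the benzhydrol (racemic, stereocentre removed in step 10), with benzyl ethers, the methyl ether and the diarylmethane units inert.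

Step 10
Reactants: 21 rac-3-{2-[2-(benzyloxy)-5-(4-benzyloxybenzyl)phenyl]ethyl}-4-(4-benzyloxybenzyl)-2-{[4-(benzyloxy)phenyl](hydroxy)methyl}-5-methoxyphenol
Product: 22 3-{2-[2-(benzyloxy)-5-(4-benzyloxybenzyl)phenyl]ethyl}-2,4-bis(4-benzyloxybenzyl)-5-methoxyphenol
Conditions: Et3SiH (3 equiv), CF3CO2H (5 equiv), CH2Cl2, 0 °C
Reagents that add atoms: none
Why: Ionic hydrogenation, in which acid ionises the doubly benzylic alcohol to a cation stabilised by the ortho-hydroxy/para-methoxy ring A (a protonated ortho-quinone methide) and by the para-benzyloxyphenyl ring, and excess silane should trap it faster than it can alkylate ring B.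

Step 11
Reactants: 22 3-{2-[2-(benzyloxy)-5-(4-benzyloxybenzyl)phenyl]ethyl}-2,4-bis(4-benzyloxybenzyl)-5-methoxyphenol
Product: 23 2,4-bis(4-hydroxybenzyl)-3-{2-[2-hydroxy-5-(4-hydroxybenzyl)phenyl]ethyl}-5-methoxyphenol
Conditions: H2 (1 atm), 10% Pd/C, EtOAc/MeOH, rt
Reagents that add atoms: none
Why: Catalytic hydrogenolysis should cleave the four aryl benzyl ethers while the diarylmethane C–C bonds, the aryl methyl ether and the arenes stay intact at one atmosphere and room temperature.

**Compound list**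

1 | methyl acetoacetate | COC(=O)CC(C)=O | starting material
2 | 4-(benzyloxy)benzyl chloride | ClCc1ccc(OCc2ccccc2)cc1 | starting material
3 | methyl acetoacetate dianion (sodium lithium salt, chelated form; formed in the flask) | [Li+].[Na+].[O-]/C(OC)=C\C(=C)[O-] | intermediate
4 | methyl 5-[4-(benzyloxy)phenyl]-3-oxopentanoate | COC(=O)CC(=O)CCc1ccc(OCc2ccccc2)cc1 | intermediate
5 | methyl 5-[4-(benzyloxy)phenyl]-3,3-dimethoxypentanoate (formed in the flask) | COC(=O)CC(OC)(OC)CCc1ccc(OCc2ccccc2)cc1 | intermediate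
6 | methyl (E)-5-[4-(benzyloxy)phenyl]-3-methoxypent-2-enoate | COC(=O)/C=C(/OC)CCc1ccc(OCc2ccccc2)cc1 | intermediate
7 | lithium (1E,3Z)-5-[4-(benzyloxy)phenyl]-1,3-dimethoxypenta-1,3-dien-1-olate (formed in the flask) | [Li+].[O-]/C(OC)=C\C(OC)=C\Cc1ccc(OCc2ccccc2)cc1 | intermediate
8 | (1Z,3Z)-5-[4-(benzyloxy)phenyl]-1,3-dimethoxy-1-(trimethylsilyloxy)penta-1,3-diene | CO/C(O[Si](C)(C)C)=C/C(OC)=C/Cc1ccc(OCc2ccccc2)cc1 | intermediate
9 | 2-(benzyloxy)-5-bromobenzaldehyde | O=Cc1cc(Br)ccc1OCc1ccccc1 | starting material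
10 | [4-(benzyloxy)benzyl]zinc chloride (LiCl complex; formed in the flask) | Cl[Zn]Cc1ccc(OCc2ccccc2)cc1 | intermediate
11 | 2-(benzyloxy)-5-[4-(benzyloxy)benzyl]benzaldehyde | O=Cc1cc(Cc2ccc(OCc3ccccc3)cc2)ccc1OCc1ccccc1 | intermediate
12 | propargyl bromide | C#CCBr | starting material
13 | allenylzinc bromide (formed in the flask) | C=C=C[Zn]Br | intermediate
14 | rac-1-{2-(benzyloxy)-5-[4-(benzyloxy)benzyl]phenyl}but-3-yn-1-ol (racemate) | C#CCC(O)c1cc(Cc2ccc(OCc3ccccc3)cc2)ccc1OCc1ccccc1 | intermediate
15 | 1-(benzyloxy)-4-[4-(benzyloxy)benzyl]-2-(but-3-yn-1-yl)benzene | C#CCCc1cc(Cc2ccc(OCc3ccccc3)cc2)ccc1OCc1ccccc1 | intermediate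
16 | 4-(benzyloxy)benzoyl chloride | O=C(Cl)c1ccc(OCc2ccccc2)cc1 | starting material
17 | 5-{2-(benzyloxy)-5-[4-(benzyloxy)benzyl]phenyl}-1-[4-(benzyloxy)phenyl]pent-2-yn-1-one | O=C(C#CCCc1cc(Cc2ccc(OCc3ccccc3)cc2)ccc1OCc1ccccc1)c1ccc(OCc2ccccc2)cc1 | intermediate
18 | (3RS,6SR)-[2-{2-[2-(benzyloxy)-5-(4-benzyloxybenzyl)phenyl]ethyl}-3-(4-benzyloxybenzyl)-4,6-dimethoxy-6-(trimethylsilyloxy)cyclohexa-1,4-dien-1-yl][4-(benzyloxy)phenyl]methanone (racemate; 3-benzyl and 6-methoxy cis; one enantiomer drawn; formed in the flask) | CO[C@]1(O[Si](C)(C)C)C=C(OC)[C@H](Cc2ccc(OCc3ccccc3)cc2)C(CCc2cc(Cc3ccc(OCc4ccccc4)cc3)ccc2OCc2ccccc2)=C1C(=O)c1ccc(OCc2ccccc2)cc1 | intermediate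
19 | [2-{2-[2-(benzyloxy)-5-(4-benzyloxybenzyl)phenyl]ethyl}-3-(4-benzyloxybenzyl)-4-methoxy-6-(trimethylsilyloxy)phenyl][4-(benzyloxy)phenyl]methanone (formed in the flask) | COc1cc(O[Si](C)(C)C)c(C(=O)c2ccc(OCc3ccccc3)cc2)c(CCc2cc(Cc3ccc(OCc4ccccc4)cc3)ccc2OCc2ccccc2)c1Cc1ccc(OCc2ccccc2)cc1 | intermediate
20 | [2-{2-[2-(benzyloxy)-5-(4-benzyloxybenzyl)phenyl]ethyl}-3-(4-benzyloxybenzyl)-6-hydroxy-4-methoxyphenyl][4-(benzyloxy)phenyl]methanone | COc1cc(O)c(C(=O)c2ccc(OCc3ccccc3)cc2)c(CCc2cc(Cc3ccc(OCc4ccccc4)cc3)ccc2OCc2ccccc2)c1Cc1ccc(OCc2ccccc2)cc1 | intermediate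
21 | rac-3-{2-[2-(benzyloxy)-5-(4-benzyloxybenzyl)phenyl]ethyl}-4-(4-benzyloxybenzyl)-2-{[4-(benzyloxy)phenyl](hydroxy)methyl}-5-methoxyphenol (racemate) | COc1cc(O)c(C(O)c2ccc(OCc3ccccc3)cc2)c(CCc2cc(Cc3ccc(OCc4ccccc4)cc3)ccc2OCc2ccccc2)c1Cc1ccc(OCc2ccccc2)cc1 | intermediate
22 | 3-{2-[2-(benzyloxy)-5-(4-benzyloxybenzyl)phenyl]ethyl}-2,4-bis(4-benzyloxybenzyl)-5-methoxyphenol | COc1cc(O)c(Cc2ccc(OCc3ccccc3)cc2)c(CCc2cc(Cc3ccc(OCc4ccccc4)cc3)ccc2OCc2ccccc2)c1Cc1ccc(OCc2ccccc2)cc1 | intermediate
23 | 2,4-bis(4-hydroxybenzyl)-3-{2-[2-hydroxy-5-(4-hydroxybenzyl)phenyl]ethyl}-5-methoxyphenol | COc1cc(O)c(Cc2ccc(O)cc2)c(CCc2cc(Cc3ccc(O)cc3)ccc2O)c1Cc1ccc(O)cc1 | target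

**Step count and risks**

Total step count: 11. Longest linear sequence: 8 steps (steps 4–11, from 2 and 9).

Steps most likely to fail:

Step 8. Both bond-forming termini are substituted, so the cycloaddition may be slow. The dienol ether may instead add through its α-carbon without closing the ring, the diene may hydrolyse or decompose on prolonged heating, or silanol may be lost in place of methanol. The fallback makes the same two ring bonds ionically and sets out from 4 and 17. The dianion of 4 (NaH, then n-BuLi, THF, 0 °C) would add through its γ-carbon to the β-carbon of 17 at −78 °C. Warming, with NaOMe in MeOH if needed, should then close the ring by Dieckmann-type attack of the dienolate α-carbon on the methyl ester. This would give the resorcinol ketone [2-{2-[2-(benzyloxy)-5-(4-benzyloxybenzyl)phenyl]ethyl}-3-(4-benzyloxybenzyl)-4,6-dihydroxyphenyl][4-(benzyloxy)phenyl]methanone F1. Its hydroxyl para to the ketone is not chelated and would be methylated selectively (MeI, K2CO3, acetone, rt), which returns to the route at 20.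

Step 4. Uncatalysed 1,2-addition of the benzylic zinc reagent to the aldehyde may compete with cross-coupling, and Wurtz homocoupling may occur during zinc insertion. The fallback sets out from 9 and uses a boron nucleophile that ignores aldehydes. Miyaura borylation (B2pin2, PdCl2(dppf), KOAc, dioxane, 80 °C) would give 2-(benzyloxy)-5-(4,4,5,5-tetramethyl-1,3,2-dioxaborolan-2-yl)benzaldehyde F2. Suzuki–Miyaura coupling of F2 with benzylic chloride 2 (Pd(PPh3)4, aqueous K2CO3, DME, 80 °C) returns to the route at 11.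

Step 6. The benzylic cation may undergo E1 elimination to the conjugated enyne or alkylate the electron-rich rings, and benzyl ethers may be partly lost in acid. The fallback sets out from 11, avoids any cation and also replaces step 5. Reduction (NaBH4, MeOH, 0 °C) would give {2-(benzyloxy)-5-[4-(benzyloxy)benzyl]phenyl}methanol F3. Bromination (PBr3, Et2O, 0 °C) would give 1-(benzyloxy)-4-[4-(benzyloxy)benzyl]-2-(bromomethyl)benzene F4. Alkylation of lithiated 1-(trimethylsilyl)propyne (n-BuLi, THF, −78 °C) with F4 would give (4-{2-(benzyloxy)-5-[4-(benzyloxy)benzyl]phenyl}but-1-yn-1-yl)trimethylsilane F5. Desilylation (K2CO3, MeOH, rt) returns to the route at 15.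

**Further compounds**

F1 | step 8 | [2-{2-[2-(benzyloxy)-5-(4-benzyloxybenzyl)phenyl]ethyl}-3-(4-benzyloxybenzyl)-4,6-dihydroxyphenyl][4-(benzyloxy)phenyl]methanone | Oc1cc(O)c(C(=O)c2ccc(OCc3ccccc3)cc2)c(CCc2cc(Cc3ccc(OCc4ccccc4)cc3)ccc2OCc2ccccc2)c1Cc1ccc(OCc2ccccc2)cc1
F2 | step 4 | 2-(benzyloxy)-5-(4,4,5,5-tetramethyl-1,3,2-dioxaborolan-2-yl)benzaldehyde | O=Cc1cc(B2OC(C)(C)C(C)(C)O2)ccc1OCc1ccccc1
F3 | step 6 | {2-(benzyloxy)-5-[4-(benzyloxy)benzyl]phenyl}methanol | OCc1cc(Cc2ccc(OCc3ccccc3)cc2)ccc1OCc1ccccc1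
F4 | step 6 | 1-(benzyloxy)-4-[4-(benzyloxy)benzyl]-2-(bromomethyl)benzene | BrCc1cc(Cc2ccc(OCc3ccccc3)cc2)ccc1OCc1ccccc1
F5 | step 6 | (4-{2-(benzyloxy)-5-[4-(benzyloxy)benzyl]phenyl}but-1-yn-1-yl)trimethylsilane | C[Si](C)(C)C#CCCc1cc(Cc2ccc(OCc3ccccc3)cc2)ccc1OCc1ccccc1
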